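## Structural features

The target 11 is a tetracycle in which a 5,7-dimethoxychroman-4-one (benzo ring A, pyranone ring C) and a 4',5'-dimethoxybenzocyclobutene (benzo ring B, cyclobutene ring D) share one atom, C3 of the chromanone (= C7' of the bicyclo[4.2.0]octatriene). This spiro atom is the only stereocentre: an all-carbon quaternary centre of S configuration bonded to the ketone carbon C4, the oxymethylene C2, the aromatic carbon C6' and the cyclobutene methylene C8'. It has no neighbouring stereocentre and no hydrogen, so it cannot epimerise by enolisation, only through opening of ring D. Ring A carries oxygen at C5, C7 and C8a (a phloroglucinol pattern); ring B is a veratrole whose OMe at C5' sits ortho to the spiro junction, so C1' is the only position ortho to C6' that is free to carry C8'. Fragile points are the strained ring D (thermal conrotatory opening to an o-xylylene would racemise C3 and lead on by hydrogen shift to a 2'-methylisoflavone; strong acid can open it), the electron-rich rings A and B (halogenation, oxidation) and the 5-OMe peri to the ketone (Lewis-acid demethylation). The real difficulty is the quaternary stereocentre held inside the four-membered ring and alpha to the ketone. The key step exploits that C3 bears both the acyl carbon C4 and the methylene C8', and that C8' ends on C1', the single free ortho position of ring B. C3–C8' can therefore be read as a former 1,1-disubstituted alkene that was acylated at C3 by C4 and whose terminus C8' was joined to the ortho C–H of its own aryl group.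

## Logic of the disconnections

**11 ⇒ 7.** The bonds cut are C4–C3 (ring C) and C8'–C1' (ring D). They are cut together because a palladium atom placed on C8' links them: acylpalladation of a C3=C8' alkene by the C4 acyl group creates C3 and leaves palladium on C8', from where it can reach the C1'–H bond. The gain is two rings, the stereocentre and all the strain from an achiral, acyclic 7 that carries no halogen on ring B. The demand on the forward step is that alkene insertion beats CO loss, that the ligand on palladium selects one alkene face, and that the five-membered palladacycle collapses to the four-membered ring.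

**7 ⇒ 6 ⇒ 5.** Only the oxidation level and leaving group at the future C4 change. Keeping C4 as an aldehyde carbon until late lets ring A come from commercial 4 with its substitution pattern fixed. The demand is that oxidation and chlorination spare the electron-rich rings and the styrene-type alkene.

**5 ⇒ 3 + 4.** The bond cut is O1–C2 (phenol oxygen to allylic CH2). This joins the two halves convergently. The demand is etherification of a hydrogen-bonded ortho-substituted phenol; the two allyl termini of 3 are equivalently substituted, so direct and allylic displacement lead to the same 5.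

**3 ⇒ 1 + 2.** The bond cut is aryl–C(alkene), the future C6'–C3 bond. Both partners are commercial; the forward step is a standard cross-coupling of a vinyl bromide.

## Other disconnections considered

**Alternative 1:** (the first that comes to mind) Cut C4–C4a and O1–C2 and keep the benzocyclobutene as a building block.
- Forward: methyl C–H arylation of dimethyl 2-(6-bromo-2,3-dimethoxyphenyl)-2-methylpropanedioate A1 would give the prochiral diester A2. Desymmetrising reduction and etherification with 3,5-dimethoxyphenol would lead to acid A3, and an intramolecular Friedel–Crafts acylation of A3 would close ring C.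
- Ground for preferring the chosen plan: ring D, the stereocentre and ring C are made in three separate operations over roughly twice as many steps. Ring B must carry a halogen at its most hindered position. The final acylation generates an acylium-type centre on a tertiary, benzylic cyclobutane carbon, a situation that invites loss of CO and opening of the strained ring.

**Alternative 2:** Cut only C3–C6' (the biomimetic bond).
- Forward: intramolecular palladium-catalysed enolate alpha-arylation of 3-(2-bromo-3,4-dimethoxybenzyl)-5,7-dimethoxychroman-4-one A4 with a chiral ligand.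
- Ground for preferring the chosen plan: the route is short, but reductive elimination would have to occur from a C-bound tertiary enolate in a five-membered palladacycle. The O-bound enolate offers an unstrained six-membered C–O closure, which is the mechanistically easier exit. The chromanone enolate can also open by beta-elimination of the phenoxide.

**Alternative 3:** Cut C3–C8' with transfer of hydrogen to C2.
- Forward: photochemical 1,5-hydrogen shift in the 2'-methylisoflavone A5 (3-(2,3-dimethoxy-6-methylphenyl)-5,7-dimethoxychromen-4-one) to an o-xylylene, then thermal conrotatory 4π closure.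
- Ground for preferring the chosen plan: the o-xylylene is planar, and its two senses of conrotation lead to the two enantiomers with no handle for absolute control. The same o-xylylene can return to A5 by a thermal suprafacial hydrogen shift, so closure competes with reversion and a resolution would still be needed.

Key step: step 5

Assumption: the sense of induction of the chiral monophosphine in step 5 cannot be predicted with confidence; the ligand antipode that delivers the (3S) product is to be fixed in a first screen, both antipodes being available.

## Route

Step 1
Reactants: 1 (2,3-dimethoxyphenyl)boronic acid; 2 2-bromoprop-2-en-1-ol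
Product: 3 2-(2,3-dimethoxyphenyl)prop-2-en-1-ol
Conditions: Pd(PPh3)4 (3 mol%), K2CO3, DME/H2O, 80 °C
Reagents that add atoms: none
Why: Suzuki–Miyaura coupling of a vinyl bromide with an arylboronic acid; the free allylic alcohol is tolerated and no stereocentre is formed.

Step 2
Reactants: 3 2-(2,3-dimethoxyphenyl)prop-2-en-1-ol; 4 2-hydroxy-4,6-dimethoxybenzaldehyde
Product: 5 2-{[2-(2,3-dimethoxyphenyl)prop-2-en-1-yl]oxy}-4,6-dimethoxybenzaldehyde
Conditions: PPh3, DIAD, THF, 0 °C to rt
Reagents that add atoms: none
Why: Mitsunobu etherification of a primary allylic alcohol with an acidic, aldehyde-conjugated phenol; direct and allylic displacement give the same ether because both allyl termini of 3 are CH2.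

Step 3
Reactants: 5 2-{[2-(2,3-dimethoxyphenyl)prop-2-en-1-yl]oxy}-4,6-dimethoxybenzaldehyde
Product: 6 2-{[2-(2,3-dimethoxyphenyl)prop-2-en-1-yl]oxy}-4,6-dimethoxybenzoic acid
Conditions: NaClO2, NaH2PO4, 2-methyl-2-butene (20 equiv), t-BuOH/THF/H2O, 0 °C to rt
Reagents that add atoms: sodium chlorite, [Na+].[O-]Cl=O
Why: Pinnick oxidation; chlorous acid oxidises only the aldehyde, and the large excess of 2-methyl-2-butene should remove hypochlorous acid before it reaches the electron-rich rings or the alkene.

Step 4
Reactants: 6 2-{[2-(2,3-dimethoxyphenyl)prop-2-en-1-yl]oxy}-4,6-dimethoxybenzoic acid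
Product: 7 2-{[2-(2,3-dimethoxyphenyl)prop-2-en-1-yl]oxy}-4,6-dimethoxybenzoyl chloride
Conditions: 1-chloro-N,N,2-trimethylprop-1-en-1-amine (1.2 equiv), CH2Cl2, 0 °C to rt; CH2Cl2 evaporated, used crude
Reagents that add atoms: 1-chloro-N,N,2-trimethylprop-1-en-1-amine, CC(C)=C(Cl)N(C)C
Why: acid chloride formation with an alpha-chloroenamine under neutral conditions; no HCl is set free that could add to the styrene-type alkene, and the amide by-product is inert in step 5.

Step 5
Reactants: 7 2-{[2-(2,3-dimethoxyphenyl)prop-2-en-1-yl]oxy}-4,6-dimethoxybenzoyl chloride
Product: 11 (3S)-4',5',5,7-tetramethoxyspiro[chromane-3,7'-bicyclo[4.2.0]octa[1,3,5]trien]-4-one, via aroylpalladium chloride 8 (not isolated), via alkylpalladium chloride 9 (not isolated), via palladacycle 10 (not isolated)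
Conditions: Pd2(dba)3 (5 mol%), chiral monophosphine L* (TADDOL-derived phosphoramidite class, 12 mol%), Cs2CO3 (2 equiv), cesium pivalate CsOPiv (30 mol%), toluene, closed vessel; 7 added over 2 h at 50 °C, then 110 °C
Reagents that add atoms: none
Why: Proposed new method: an acyl-initiated domino Heck/C–H arylation in which zerovalent palladium adds into the C–Cl bond of 7 to give aroylpalladium chloride 8, whose electron-rich, 2,6-dialkoxy-flanked aroyl group holds CO well enough for the tethered 1,1-disubstituted alkene to insert syn into the Pd–acyl bond before decarbonylation. This insertion closes ring C in the 6-exo-trig mode (C4–C3 bond) and gives alkylpalladium chloride 9, which has no beta-hydrogen and therefore persists. The new stereocentre C3 is set in this insertion alone, by the chiral phosphine on palladium choosing the face of the prochiral alkene; C3 is quaternary and is not touched again. Carbonate/pivalate-assisted concerted metalation–deprotonation then takes the only ortho C–H of the 2,3-dimethoxyphenyl ring (the other ortho position carries OMe, and ring A offers no C–H within reach of a five-membered metallacycle) to give palladacycle 10. C(sp2)–C(sp3) reductive elimination from 10 closes ring D by extrusion of palladium from a five-membered metallacycle and returns zerovalent palladium. The closest known reaction types are the domino Heck/C–H activation of aryl halides and carbamoyl chlorides carrying a 2-arylallyl group, which runs through the same neopentyl-type alkylpalladium and spiro palladacycle, and the methyl C–H arylation route to benzocyclobutenes, which ends in the same reductive elimination. Selectivity needed: acyl- before aryl-palladation (aroyl electronics, mild temperature during the addition), 6-exo over 7-endo insertion (tether length) and a single C–H site (substitution pattern of ring B).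

## Compound list

1 | (2,3-dimethoxyphenyl)boronic acid | COc1cccc(B(O)O)c1OC | starting material
2 | 2-bromoprop-2-en-1-ol | OCC(Br)=C | starting material
3 | 2-(2,3-dimethoxyphenyl)prop-2-en-1-ol | OCC(=C)c1cccc(OC)c1OC | intermediate
4 | 2-hydroxy-4,6-dimethoxybenzaldehyde | COc1cc(O)c(C=O)c(OC)c1 | starting material
5 | 2-{[2-(2,3-dimethoxyphenyl)prop-2-en-1-yl]oxy}-4,6-dimethoxybenzaldehyde | COc1cc(OCC(=C)c2cccc(OC)c2OC)c(C=O)c(OC)c1 | intermediate
6 | 2-{[2-(2,3-dimethoxyphenyl)prop-2-en-1-yl]oxy}-4,6-dimethoxybenzoic acid | COc1cc(OCC(=C)c2cccc(OC)c2OC)c(C(=O)O)c(OC)c1 | intermediate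
7 | 2-{[2-(2,3-dimethoxyphenyl)prop-2-en-1-yl]oxy}-4,6-dimethoxybenzoyl chloride | COc1cc(OCC(=C)c2cccc(OC)c2OC)c(C(=O)Cl)c(OC)c1 | intermediate
8 | aroylpalladium chloride from 7 (divalent palladium, phosphine not drawn) | COc1cc(OCC(=C)c2cccc(OC)c2OC)c(C(=O)[Pd]Cl)c(OC)c1 | intermediate
9 | [3-(2,3-dimethoxyphenyl)-5,7-dimethoxy-4-oxochroman-3-yl]methylpalladium chloride, C3 configured as in 11 (divalent palladium, phosphine not drawn) | COc1cc(OC)c2c(c1)OC[C@@](c1cccc(OC)c1OC)(C[Pd]Cl)C2=O | intermediate
10 | five-membered C(aryl),C(alkyl)-palladacycle, palladium bonded to C8' and C1', C3 configured as in 11 (divalent palladium, phosphine not drawn) | COc1cc(OC)c2c(c1)OC[C@@]1(C[Pd]c3ccc(OC)c(OC)c31)C2=O | intermediate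
11 | (3S)-4',5',5,7-tetramethoxyspiro[chromane-3,7'-bicyclo[4.2.0]octa[1,3,5]trien]-4-one (CH2 of the cyclobutene = C8', OMe on ring B at C4' and C5') | COc1cc(OC)c2c(c1)OC[C@@]1(Cc3ccc(OC)c(OC)c31)C2=O | target

## Step count and risks

Total step count: 5. Longest linear sequence: 5 steps (1 or 2 to 11).

**Step 5 (key step, proposed new method).** Three processes are most likely to go wrong.
- Loss of CO from the aroylpalladium species before alkene insertion would divert the cascade into 5-exo arylpalladation.
- The ketone-chelated alkylpalladium stage may stall, so that C–H palladation or the strain-building reductive elimination does not turn over.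
- A monodentate ligand may give weak facial selection in the insertion.

Fallback with known chemistry, setting out from 4 and coming back at 11: commercial 4-bromo-1,2-dimethoxybenzene is deprotonated between OMe and Br (LDA, THF, −78 °C) and quenched with iodine to give 1-bromo-2-iodo-3,4-dimethoxybenzene F1. Suzuki coupling at the C–I bond with 2-(4,4,5,5-tetramethyl-1,3,2-dioxaborolan-2-yl)prop-2-en-1-ol [Pd(PPh3)4, K2CO3] should give 2-(6-bromo-2,3-dimethoxyphenyl)prop-2-en-1-ol F2. Mitsunobu etherification of F2 with 4 gives 2-{[2-(6-bromo-2,3-dimethoxyphenyl)prop-2-en-1-yl]oxy}-4,6-dimethoxybenzaldehyde F3. Enantioselective intramolecular hydroacylation of the unactivated alkene with a chiral triazolium-derived N-heterocyclic carbene (DBU, dioxane, 80 °C) sets the quaternary centre in (3S)-3-(6-bromo-2,3-dimethoxyphenyl)-5,7-dimethoxy-3-methylchroman-4-one F4. Methyl C(sp3)–H arylation [Pd(OAc)2, P(t-Bu)3·HBF4, K2CO3, DMF, 130 °C] then closes ring D and rejoins the route at 11.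

**Step 4.** Electrophilic attack of the activated acyl group on the electron-rich alkene, or hydrolysis on handling, could erode the acid chloride before it meets palladium. Fallback, setting out from 6 and coming back at 11: deoxyfluorination (cyanuric fluoride, pyridine, CH2Cl2) gives 2-{[2-(2,3-dimethoxyphenyl)prop-2-en-1-yl]oxy}-4,6-dimethoxybenzoyl fluoride F5. F5 can be chromatographed, is inert to carbonate, and enters step 5 in place of 7 by oxidative addition of its C–F bond to zerovalent palladium.

**Step 3.** Incomplete scavenging of hypochlorous acid would lead to ring chlorination or chlorohydrin formation at the alkene, and the strongly donor-substituted aldehyde may oxidise slowly. Fallback, setting out from 3 and coming back at 6: Mitsunobu etherification of 3 with commercial methyl 2-hydroxy-4,6-dimethoxybenzoate gives methyl 2-{[2-(2,3-dimethoxyphenyl)prop-2-en-1-yl]oxy}-4,6-dimethoxybenzoate F6, which is saponified (KOH, EtOH/H2O, reflux) to 6. The carboxyl oxidation level is then carried from the start and no oxidant is used.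

**Step 2.** Low conversion is possible because the phenol is ortho-disubstituted and internally hydrogen-bonded, with competing alkylation of the hydrazide. Fallback, setting out from 3 and coming back at 5: 3 is converted (PBr3, Et2O, 0 °C) into 1-(3-bromoprop-1-en-2-yl)-2,3-dimethoxybenzene F7, which alkylates the potassium phenoxide of 4 (K2CO3, DMF, 50 °C) to give 5.

## Further compounds

F1 | step 5 | 1-bromo-2-iodo-3,4-dimethoxybenzene | COc1ccc(Br)c(I)c1OC
F2 | step 5 | 2-(6-bromo-2,3-dimethoxyphenyl)prop-2-en-1-ol | OCC(=C)c1c(Br)ccc(OC)c1OC
F3 | step 5 | 2-{[2-(6-bromo-2,3-dimethoxyphenyl)prop-2-en-1-yl]oxy}-4,6-dimethoxybenzaldehyde | COc1cc(OCC(=C)c2c(Br)ccc(OC)c2OC)c(C=O)c(OC)c1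
F4 | step 5 | (3S)-3-(6-bromo-2,3-dimethoxyphenyl)-5,7-dimethoxy-3-methylchroman-4-one | COc1cc(OC)c2c(c1)OC[C@](C)(c1c(Br)ccc(OC)c1OC)C2=O
F5 | step 4 | 2-{[2-(2,3-dimethoxyphenyl)prop-2-en-1-yl]oxy}-4,6-dimethoxybenzoyl fluoride | COc1cc(OCC(=C)c2cccc(OC)c2OC)c(C(=O)F)c(OC)c1
F6 | step 3 | methyl 2-{[2-(2,3-dimethoxyphenyl)prop-2-en-1-yl]oxy}-4,6-dimethoxybenzoate | COC(=O)c1c(OC)cc(OC)cc1OCC(=C)c1cccc(OC)c1OC
F7 | step 2 | 1-(3-bromoprop-1-en-2-yl)-2,3-dimethoxybenzene | BrCC(=C)c1cccc(OC)c1OC
A1 | alternative 1 | dimethyl 2-(6-bromo-2,3-dimethoxyphenyl)-2-methylpropanedioate | COC(=O)C(C)(C(=O)OC)c1c(Br)ccc(OC)c1OC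
A2 | alternative 1 | dimethyl 4,5-dimethoxybicyclo[4.2.0]octa-1,3,5-triene-7,7-dicarboxylate | COC(=O)C1(C(=O)OC)Cc2ccc(OC)c(OC)c21
A3 | alternative 1 | (7S)-7-[(3,5-dimethoxyphenoxy)methyl]-4,5-dimethoxybicyclo[4.2.0]octa-1,3,5-triene-7-carboxylic acid | COc1cc(OC)cc(OC[C@@]2(Cc3ccc(OC)c(OC)c32)C(=O)O)c1
A4 | alternative 2 | 3-(2-bromo-3,4-dimethoxybenzyl)-5,7-dimethoxychroman-4-one | COc1cc(OC)c2c(c1)OCC(Cc1ccc(OC)c(OC)c1Br)C2=O
A5 | alternative 3 | 3-(2,3-dimethoxy-6-methylphenyl)-5,7-dimethoxy-4H-chromen-4-one | COc1cc(OC)c2c(c1)occ(-c1c(C)ccc(OC)c1OC)c2=O
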